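**Plan**
The target is 1-(4-hydroxyphenyl)octadecan-5-one, numbered from the benzylic carbon C1 (ketone C5, methyl C18). It is achiral, so no stereochemistry has to be set or preserved.
The retrosynthesis first masks the phenol O–H as O–Ts, then cuts C11–C12 inside the C6–C18 polymethylene run, and last cuts C4–C5 next to the carbonyl.
The enabling feature is that C11 and C12 are both unbranched CH2 groups, with C11 six CH2 groups from the C5 carbonyl and eleven atoms from the benzene ring. Each cut end therefore maps onto a plain primary radical and so onto a simple carboxylic acid: octanoic acid for C12–C18 and an 8-oxododecanoic acid for C1–C11. Two carbons of like polarity are joined by anodic double decarboxylation (mixed Kolbe electrolysis).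
The helper is the aryl tosylate, which makes the benzene ring electron-poor so that the carboxylates, not the arene, are oxidised. It comes off in the last step.
In the forward direction the arylbutyl unit C1–C4 (as a zinc reagent) is joined to a C8 suberate unit (C5–C11 plus the sacrificial carboxyl carbon), then heptyl C12–C18 is added by electrolysis, then the tosylate is cleaved.

Key step: step 5

Remark: the target SMILES contains no stereocentre and no C=C bond, so the request for a single enantiomer has no bearing here. Compounds 1, 4 and 8 are taken as commercially available.

Step 1
Reactants: 1 4-(4-hydroxyphenyl)butan-1-ol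
Product: 2 4-[4-(tosyloxy)phenyl]butyl 4-methylbenzenesulfonate
Conditions: TsCl (2.4 equiv), Et3N (3 equiv), DMAP (5 mol%), CH2Cl2, 0 °C → rt
Reagents that add atoms: p-toluenesulfonyl chloride (TsCl), Cc1ccc(cc1)S(=O)(=O)Cl
Why: Standard DMAP-catalysed O-sulfonylation of both hydroxyl groups should go to completion with excess TsCl, so that one reagent both activates the primary alcohol as a leaving group and masks the phenol as an electron-poor, oxidation-resistant aryl sulfonate.

Step 2
Reactants: 2 4-[4-(tosyloxy)phenyl]butyl 4-methylbenzenesulfonate
Product: 3 4-(4-iodobutyl)phenyl 4-methylbenzenesulfonate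
Conditions: NaI (3 equiv), acetone, reflux
Reagents that add atoms: sodium iodide, [Na+].[I-]
Why: This is a Finkelstein-type SN2 displacement in which iodide can attack only the sp3 carbon of the alkyl tosylate, while the aryl tosylate has no substitution pathway and precipitation of the sulfonate salt from acetone drives the exchange.

Step 3
Reactants: 3 4-(4-iodobutyl)phenyl 4-methylbenzenesulfonate; 4 methyl 8-chloro-8-oxooctanoate
Product: 6 methyl 8-oxo-12-[4-(tosyloxy)phenyl]dodecanoate, via alkylzinc iodide 5 (not isolated)
Conditions: Zn dust (1.5 equiv, activated with cat. BrCH2CH2Br/TMSCl), LiCl, THF, 40 °C; then 4 (1.1 equiv), Pd(PPh3)4 (3 mol%), THF–toluene, 0 °C → rt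
Reagents that add atoms: zinc dust, [Zn] (its atom stands only in intermediate 5)
Why: Direct zinc insertion into the primary C–I bond followed by palladium-catalysed acylation of the alkylzinc iodide (Negishi-type ketone synthesis) should stop cleanly at the ketone, because the zinc reagent adds neither to the new ketone nor to the methyl ester or the aryl sulfonate, and Pd(PPh3)4 does not insert into aryl tosylates.

Step 4
Reactants: 6 methyl 8-oxo-12-[4-(tosyloxy)phenyl]dodecanoate
Product: 7 8-oxo-12-[4-(tosyloxy)phenyl]dodecanoic acid
Conditions: LiOH (2 equiv), THF–MeOH–H2O, 0 °C → rt; then 1 M HCl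
Reagents that add atoms: lithium hydroxide, [Li+].[OH-]
Why: In this ester saponification (BAC2) hydroxide should attack the unhindered methyl ester far faster than the sulfur of the aryl tosylate at or below room temperature, which leaves ketone and sulfonate in place.

Step 5
Reactants: 7 8-oxo-12-[4-(tosyloxy)phenyl]dodecanoic acid; 8 octanoic acid
Product: 9 4-(5-oxooctadecyl)phenyl 4-methylbenzenesulfonate
Conditions: 8 (6 equiv), KOH (5 mol% of total acid), MeOH, smooth Pt anode/Pt cathode, undivided cell, ca. 0.25 A cm⁻², 35–40 °C, ca. 1.3 F per mol of total acid (stopped when the electrolyte turns neutral)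
Reagents that add atoms: none
Why: In the weakly acidic, partly neutralised methanol the carboxylates of 7 and 8 are each oxidised by one electron at the platinum anode, lose CO2 and give the 7-oxo-11-arylundecyl and heptyl radicals in high local concentration at the electrode, where they combine to form the C11–C12 bond, while the carboxyl protons are discharged as H2 at the platinum cathode long before the ketone or the sulfonate could be reduced. The closest known reaction type is the mixed (crossed) Kolbe electrolysis of a fatty acid with a remote oxoalkanoic acid or an ω-arylalkanoic acid. No ring is closed and no stereocentre is formed. Cross- versus homo-coupling is statistical, so the cheap acid 8 is taken in sixfold excess to channel the radical from 7 into 9, and the tetradecane formed alongside is an apolar hydrocarbon that should part from 9 on a short silica column. The radical pathway is secured over two-electron oxidation to a cation (Hofer–Moest path) because both radicals are unbranched and primary with no α-donor, the C5 carbonyl lies six CH2 groups away, and platinum, high current density and a low degree of neutralisation are used, while the only intramolecular outlets (seven-membered attack on C=O, 1,5-hydrogen shift) are far slower than radical combination at the electrode. Chemoselectivity for carboxylate over arene rests on the O-tosyl group, which makes both benzene rings harder to oxidise than the plain alkylbenzenes that such electrolyses tolerate, whereas a free phenol or its methyl ether would be oxidised first.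

Step 6
Reactants: 9 4-(5-oxooctadecyl)phenyl 4-methylbenzenesulfonate
Product: 10 1-(4-hydroxyphenyl)octadecan-5-one
Conditions: NaOH (5 equiv), MeOH–THF–H2O, 65 °C; then 1 M HCl
Reagents that add atoms: none
Why: Alkaline S–O cleavage of an aryl sulfonate (hydroxide attack at sulfur with loss of the phenoxide) should free the phenol, while the saturated dialkyl ketone has no base-labile neighbour and its self-aldol equilibrium lies on the side of the ketone.

**Compound list**
1 | 4-(4-hydroxyphenyl)butan-1-ol | OCCCCc1ccc(O)cc1 | starting material
2 | 4-[4-(tosyloxy)phenyl]butyl 4-methylbenzenesulfonate | Cc1ccc(cc1)S(=O)(=O)OCCCCc1ccc(OS(=O)(=O)c2ccc(C)cc2)cc1 | intermediate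
3 | 4-(4-iodobutyl)phenyl 4-methylbenzenesulfonate | ICCCCc1ccc(OS(=O)(=O)c2ccc(C)cc2)cc1 | intermediate
4 | methyl 8-chloro-8-oxooctanoate | COC(=O)CCCCCCC(=O)Cl | starting material
5 | {4-[4-(tosyloxy)phenyl]butyl}zinc iodide | I[Zn]CCCCc1ccc(OS(=O)(=O)c2ccc(C)cc2)cc1 | intermediate
6 | methyl 8-oxo-12-[4-(tosyloxy)phenyl]dodecanoate | COC(=O)CCCCCCC(=O)CCCCc1ccc(OS(=O)(=O)c2ccc(C)cc2)cc1 | intermediate
7 | 8-oxo-12-[4-(tosyloxy)phenyl]dodecanoic acid | OC(=O)CCCCCCC(=O)CCCCc1ccc(OS(=O)(=O)c2ccc(C)cc2)cc1 | intermediate
8 | octanoic acid | CCCCCCCC(=O)O | starting material
9 | 4-(5-oxooctadecyl)phenyl 4-methylbenzenesulfonate | CCCCCCCCCCCCCC(=O)CCCCc1ccc(OS(=O)(=O)c2ccc(C)cc2)cc1 | intermediate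
10 | 1-(4-hydroxyphenyl)octadecan-5-one | CCCCCCCCCCCCCC(=O)CCCCc1ccc(O)cc1 | target

Total step count: 6. Longest linear sequence: 6 (1 → 2 → 3 → 6 → 7 → 9 → 10).

**Steps most likely to fail**

Step 5. Three processes could erode the coupling: anodic attack on the arene or its benzylic C–H bonds, fouling of the anode by the lipophilic products, and statistical diversion into homo-coupling. The fallback sets out from 7 and comes back at 9. It replaces the anodic radical–radical union by a reductive, inherently cross-selective nickel coupling. Esterification of 7 with N-hydroxyphthalimide (DIC, cat. DMAP, CH2Cl2) would give the redox-active ester 1,3-dioxoisoindolin-2-yl 8-oxo-12-[4-(tosyloxy)phenyl]dodecanoate F1. Heptylmagnesium bromide and ZnCl2 (0.5 equiv) in THF would give diheptylzinc F2. F1 and F2 would then be joined with NiCl2·glyme/4,4'-di-tert-butyl-2,2'-bipyridine in THF–DMF at rt (nickel-catalysed decarboxylative alkyl–alkyl Negishi-type coupling). This forms the same C11–C12 bond, tolerates the ketone and never exposes the arene to an oxidising potential.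

Step 3. Zinc insertion could be sluggish or incomplete, the iodide could homocouple reductively, and the zinc reagent could be protonated by traces of moisture before acyl transfer. The fallback sets out from 3 and 4 and comes back at 6. No organometallic reagent is preformed. The two electrophiles are coupled directly by nickel-catalysed reductive cross-electrophile acylation (NiCl2·glyme, 4,4'-di-tert-butyl-2,2'-bipyridine, Mn powder, DMA, 0 °C → rt). In this reaction the alkyl iodide is turned into a radical that is captured at an acyl-nickel species. This fallback makes no new compound (F0).

Step 4. Hydroxide attack at sulfur during the saponification could remove part of the aryl tosylate and expose the phenol before the electrolysis. The fallback sets out from 3 (through the zinc reagent 5) and comes back at 7, and it carries no ester at all. Compound 5 is acylated under the same palladium catalysis with a fourfold excess of octanedioyl dichloride (suberoyl chloride) to give 8-oxo-12-[4-(tosyloxy)phenyl]dodecanoyl chloride F3. F3 is hydrolysed by water during a non-basic work-up together with the surplus diacid chloride. The suberic acid formed alongside is removed by washing with warm water and chromatography.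

**Further compounds**
F1 | step 5 | 1,3-dioxoisoindolin-2-yl 8-oxo-12-[4-(tosyloxy)phenyl]dodecanoate | O=C(CCCCCCC(=O)CCCCc1ccc(OS(=O)(=O)c2ccc(C)cc2)cc1)ON1C(=O)c2ccccc2C1=O
F2 | step 5 | diheptylzinc | CCCCCCC[Zn]CCCCCCC
F0 | step 3 | none | none
F3 | step 4 | 8-oxo-12-[4-(tosyloxy)phenyl]dodecanoyl chloride | ClC(=O)CCCCCCC(=O)CCCCc1ccc(OS(=O)(=O)c2ccc(C)cc2)cc1
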